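**Retrosynthetic overview**
1. The target comes from the 4‑O‑vanilloyl dauca‑5,8‑diene by epoxidation of C8=C9 and hydroboration–oxidation of C5=C6, which set C8, C9, C5 and C6 last.
2. The diene ester comes from a bicyclic dienone by 1,2‑addition of isopropylmagnesium chloride and in‑situ acylation with a silyl‑protected vanilloyl chloride built from catechol, MeI and CO2.
3. The seven‑membered ring is closed by ring‑closing metathesis of an allyl and a methallyl terminus.
4. The five‑membered ring comes from gold‑catalysed ring expansion (1,2‑alkyl shift) of a 1‑alkynylcyclobutanol, which creates the C4 ketone and the C5=C6 alkene.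
5. The quaternary C1 comes from enantioselective α‑allylation of 2‑methylcyclobutanone; ring order is four‑membered, then five‑membered, then seven‑membered.

Assumption: the ester is on the tertiary C4 oxygen and the C6 hydroxyl is free, as the SMILES is written; daucane numbering is used for the bicyclic compounds (C1 quaternary ring‑fusion carbon, C4 carbinol carbon with isopropyl, C5 ring‑fusion CH, C6 carbinol, C8 methyl‑bearing carbon).
Assumption: TRIP, the 3,3'‑bis(2,4,6‑triisopropylphenyl)‑1,1'‑binaphthyl‑2,2'‑diyl hydrogen phosphate, is used in step 1 as whichever enantiomer gives the R ketone 3.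

**Step 1**
Reactants: 1 2‑methylcyclobutan‑1‑one (racemic); 2 prop‑2‑en‑1‑ol
Product: 3 (R)‑2‑methyl‑2‑(prop‑2‑en‑1‑yl)cyclobutan‑1‑one
Conditions: Pd2(dba)3 (2.5 mol %), tBuXPhos (11 mol %), TRIP (10 mol %, enantiomer giving (R)‑3), CO2 (1 atm), cyclohexane, 40 °C
Reagents that add atoms: none
Why: Proposed new method: the phosphoric acid enolises 1 to the more substituted enol, CO2 turns allyl alcohol into a carbonic half‑ester that ionises to a π‑allylpalladium cation paired with the chiral phosphate, and C–C bond formation inside this ion pair sets the quaternary centre (future C1); the closest known reaction is the direct palladium/chiral phosphoric acid α‑allylation (Tsuji–Trost type) of α‑branched cyclohexanones with allyl alcohol, not yet shown on the more strained, less easily enolised cyclobutanones.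

**Step 2**
Reactants: 4 3‑chloro‑2‑methylprop‑1‑ene; 5 ethynylmagnesium bromide
Product: 6 2‑methylpent‑1‑en‑4‑yne
Conditions: CuCl (5 mol %), THF, 0 → 45 °C
Reagents that add atoms: none
Why: Copper‑catalysed SN2 coupling of an alkynyl Grignard reagent with an allylic chloride gives the skipped enyne; no stereocentre is formed.

**Step 3**
Reactants: 6 2‑methylpent‑1‑en‑4‑yne; 3 (R)‑2‑methyl‑2‑(prop‑2‑en‑1‑yl)cyclobutan‑1‑one
Product: 8 (2R)‑2‑methyl‑1‑(4‑methylpent‑4‑en‑1‑yn‑1‑yl)‑2‑(prop‑2‑en‑1‑yl)cyclobutan‑1‑ol (both carbinol epimers), via lithium acetylide 7 (not isolated)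
Conditions: n‑BuLi, THF, −78 °C; then 3, −78 → 0 °C; H2O
Reagents that add atoms: none
Why: Acetylide 1,2‑addition (alkynylation) to the strained, electrophilic cyclobutanone; the new carbinol centre is a mixture that does not matter because it becomes the carbonyl carbon in step 4.

**Step 4**
Reactants: 8 (2R)‑2‑methyl‑1‑(4‑methylpent‑4‑en‑1‑yn‑1‑yl)‑2‑(prop‑2‑en‑1‑yl)cyclobutan‑1‑ol
Product: 9 (2E,3R)‑3‑methyl‑2‑(3‑methylbut‑3‑en‑1‑ylidene)‑3‑(prop‑2‑en‑1‑yl)cyclopentan‑1‑one
Conditions: (4‑CF3C6H4)3PAuCl (2 mol %), AgSbF6 (2 mol %), CH2Cl2, 23 °C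
Reagents that add atoms: none
Why: Gold‑catalysed ring expansion of a 1‑alkynylcyclobutanol (semipinacol‑type 1,2‑alkyl shift onto the π‑activated alkyne): the more substituted ring carbon migrates with retention and anti to gold, so the cyclopentanone forms with the quaternary centre intact and the E‑alkylidene that places the side chain cis to it.

**Step 5**
Reactants: 9 (2E,3R)‑3‑methyl‑2‑(3‑methylbut‑3‑en‑1‑ylidene)‑3‑(prop‑2‑en‑1‑yl)cyclopentan‑1‑one
Product: 10 (3aR)‑3a,6‑dimethyl‑3,3a,4,7‑tetrahydroazulen‑1(2H)‑one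
Conditions: second‑generation Grubbs catalyst RuCl2(=CHPh)(PCy3)(H2IMes) (5 mol %), CH2Cl2 (5 mM), 40 °C
Reagents that add atoms: none
Why: Ring‑closing olefin metathesis of the allyl and methallyl termini closes the seven‑membered ring as the trisubstituted C8=C9 alkene; the electron‑poor trisubstituted enone alkene does not take part.

**Step 6**
Reactants: 11 benzene‑1,2‑diol (catechol)
Product: 12 2‑methoxyphenol
Conditions: MeI (1.0 equiv), K2CO3, acetone, 56 °C
Reagents that add atoms: iodomethane (CI)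
Why: Williamson mono‑O‑methylation of catechol; the statistical mixture is separated by distillation.

**Step 7**
Reactants: 12 2‑methoxyphenol
Product: 14 (4‑bromo‑2‑methoxyphenoxy)(tert‑butyl)dimethylsilane, via bromophenol 13 (not isolated)
Conditions: NBS, DMF, 0 °C; then imidazole, TBSCl, 23 °C
Reagents that add atoms: N‑bromosuccinimide (O=C1CCC(=O)N1Br); tert‑butyldimethylsilyl chloride (CC(C)(C)[Si](C)(C)Cl)
Why: Electrophilic aromatic bromination goes para to the free phenol, the stronger director, and the phenol is then silylated in the same pot.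

**Step 8**
Reactants: 14 (4‑bromo‑2‑methoxyphenoxy)(tert‑butyl)dimethylsilane
Product: 17 4‑(tert‑butyldimethylsilyloxy)‑3‑methoxybenzoyl chloride, via aryllithium 15 (not isolated), via lithium carboxylate 16 (not isolated)
Conditions: n‑BuLi, THF, −78 °C; CO2; then (COCl)2, DMF (cat.), 0 → 23 °C; used crude
Reagents that add atoms: carbon dioxide (O=C=O); oxalyl chloride (O=C(Cl)C(Cl)=O)
Why: Bromine–lithium exchange, carboxylation of the aryllithium, and conversion of the carboxylate into the acid chloride with oxalyl chloride under Vilsmeier‑type activation.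

**Step 9**
Reactants: 10 (3aR)‑3a,6‑dimethyl‑3,3a,4,7‑tetrahydroazulen‑1(2H)‑one; 18 isopropylmagnesium chloride; 17 4‑(tert‑butyldimethylsilyloxy)‑3‑methoxybenzoyl chloride
Product: 21 (1R,4R)‑dauca‑5,8‑dien‑4‑yl 4‑hydroxy‑3‑methoxybenzoate, via magnesium alkoxide 19 (not isolated), via silyl‑protected ester 20 (not isolated)
Conditions: 18, LaCl3·2LiCl (0.3 equiv), THF, −20 → 0 °C; then 17, DMAP, 0 → 23 °C; then Bu4NF, AcOH, THF, 0 °C
Reagents that add atoms: none
Why: Lanthanum‑promoted Grignard 1,2‑addition to the enone from the face opposite the angular methyl group (as in angularly methylated hydrindanones) sets C4 with oxygen cis to that methyl, the tertiary alkoxide is acylated in situ so no free tertiary alcohol has to be esterified, and buffered fluoride removes the aryl silyl ether.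

**Step 10**
Reactants: 21 (1R,4R)‑dauca‑5,8‑dien‑4‑yl 4‑hydroxy‑3‑methoxybenzoate
Product: 22 (1R,4R,8R,9S)‑8,9‑epoxydauc‑5‑en‑4‑yl 4‑hydroxy‑3‑methoxybenzoate (8α,9α‑epoxide)
Conditions: m‑CPBA (1.05 equiv), CH2Cl2, −20 → 0 °C
Reagents that add atoms: 3‑chloroperbenzoic acid (O=C(OO)c1cccc(Cl)c1)
Why: Prilezhaev epoxidation picks the electron‑rich, unhindered C8=C9 alkene (C5=C6 is deactivated by the allylic ester and flanked by two fully substituted carbons) and is expected to attack the face opposite the angular methyl group.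

**Step 11**
Reactants: 22 (1R,4R,8R,9S)‑8,9‑epoxydauc‑5‑en‑4‑yl 4‑hydroxy‑3‑methoxybenzoate
Product: 24 (1R,4R,5S,6S,8R,9S)‑8,9‑epoxy‑6‑hydroxydaucan‑4‑yl 4‑hydroxy‑3‑methoxybenzoate (target), via alkylborane 23 (not isolated)
Conditions: BH3·SMe2 (3 equiv), THF, 0 → 23 °C; then NaBO3·4H2O, THF–H2O, 23 °C
Reagents that add atoms: sodium perborate ([Na+].[Na+].O[B-]1(O)OO[B-](O)(O)OO1)
Why: Hydroboration–oxidation adds H to C5 and boron to C6 in a syn, anti‑Markovnikov fashion from the face opposite the angular methyl and the allylic acyloxy group (as in the 5α,6α‑selective hydroboration of 5‑ene steroids), and oxidation with retention gives the trans ring fusion and the 6α‑alcohol in one step.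

**Compound list**
1 | 2‑methylcyclobutan‑1‑one (racemic) | CC1CCC1=O | starting material
2 | prop‑2‑en‑1‑ol | C=CCO | starting material
3 | (R)‑2‑methyl‑2‑(prop‑2‑en‑1‑yl)cyclobutan‑1‑one | O=C1CC[C@]1(C)CC=C | intermediate
4 | 3‑chloro‑2‑methylprop‑1‑ene | C=C(C)CCl | starting material
5 | ethynylmagnesium bromide | C#C[Mg]Br | starting material
6 | 2‑methylpent‑1‑en‑4‑yne | C=C(C)CC#C | intermediate
7 | (4‑methylpent‑4‑en‑1‑yn‑1‑yl)lithium | [Li]C#CCC(C)=C | intermediate
8 | (2R)‑2‑methyl‑1‑(4‑methylpent‑4‑en‑1‑yn‑1‑yl)‑2‑(prop‑2‑en‑1‑yl)cyclobutan‑1‑ol, both carbinol epimers | OC1(C#CCC(C)=C)CC[C@]1(C)CC=C | intermediate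
9 | (2E,3R)‑3‑methyl‑2‑(3‑methylbut‑3‑en‑1‑ylidene)‑3‑(prop‑2‑en‑1‑yl)cyclopentan‑1‑one | O=C1CC[C@](C)(CC=C)/C1=C\CC(C)=C | intermediate
10 | (3aR)‑3a,6‑dimethyl‑3,3a,4,7‑tetrahydroazulen‑1(2H)‑one | O=C1CC[C@]2(C)CC=C(C)CC=C12 | intermediate
11 | benzene‑1,2‑diol | Oc1ccccc1O | starting material
12 | 2‑methoxyphenol | COc1ccccc1O | intermediate
13 | 4‑bromo‑2‑methoxyphenol | COc1cc(Br)ccc1O | intermediate
14 | (4‑bromo‑2‑methoxyphenoxy)(tert‑butyl)dimethylsilane | COc1cc(Br)ccc1O[Si](C)(C)C(C)(C)C | intermediate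
15 | [4‑(tert‑butyldimethylsilyloxy)‑3‑methoxyphenyl]lithium | COc1cc([Li])ccc1O[Si](C)(C)C(C)(C)C | intermediate
16 | lithium 4‑(tert‑butyldimethylsilyloxy)‑3‑methoxybenzoate | COc1cc(C(=O)[O-])ccc1O[Si](C)(C)C(C)(C)C.[Li+] | intermediate
17 | 4‑(tert‑butyldimethylsilyloxy)‑3‑methoxybenzoyl chloride | COc1cc(C(Cl)=O)ccc1O[Si](C)(C)C(C)(C)C | intermediate
18 | isopropylmagnesium chloride | CC(C)[Mg]Cl | starting material
19 | chloromagnesium (1R,4R)‑dauca‑5,8‑dien‑4‑olate | Cl[Mg]O[C@@]1(C(C)C)CC[C@]2(C)CC=C(C)CC=C21 | intermediate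
20 | (1R,4R)‑dauca‑5,8‑dien‑4‑yl 4‑(tert‑butyldimethylsilyloxy)‑3‑methoxybenzoate | COc1cc(C(=O)O[C@@]2(C(C)C)CC[C@]3(C)CC=C(C)CC=C32)ccc1O[Si](C)(C)C(C)(C)C | intermediate
21 | (1R,4R)‑dauca‑5,8‑dien‑4‑yl 4‑hydroxy‑3‑methoxybenzoate | COc1cc(C(=O)O[C@@]2(C(C)C)CC[C@]3(C)CC=C(C)CC=C32)ccc1O | intermediate
22 | (1R,4R,8R,9S)‑8,9‑epoxydauc‑5‑en‑4‑yl 4‑hydroxy‑3‑methoxybenzoate | COc1cc(C(=O)O[C@@]2(C(C)C)CC[C@]3(C)C[C@@H]4O[C@]4(C)CC=C32)ccc1O | intermediate
23 | 6α‑boryl‑8α,9α‑epoxy‑5α‑daucan‑4β‑yl 4‑(boryloxy)‑3‑methoxybenzoate | COc1cc(C(=O)O[C@@]2(C(C)C)CC[C@]3(C)C[C@@H]4O[C@]4(C)C[C@H](B)[C@H]32)ccc1OB | intermediate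
24 | (1R,4R,5S,6S,8R,9S)‑8,9‑epoxy‑6‑hydroxydaucan‑4‑yl 4‑hydroxy‑3‑methoxybenzoate | COc1cc(C(=O)O[C@@]2(C(C)C)CC[C@]3(C)C[C@@H]4O[C@]4(C)C[C@H](O)[C@H]32)ccc1O | target

**Step count and risks**
Total: 11 steps. Longest linear sequence: 7 steps (1, 3, 4, 5, 9, 10, 11).

Step 1 (the proposed new allylation) may fail through slow enolisation of the strained ketone, allylation at the unsubstituted α‑carbon, or low enantiomeric excess. The fallback uses known chemistry, sets out from 1 and comes back at 3. Ketone 1 is converted under thermodynamic conditions (Me3SiCl, NaI, Et3N, MeCN) into the more substituted silyl enol ether 1‑methyl‑2‑(trimethylsilyloxy)cyclobut‑1‑ene F1. F1 then undergoes the fluoride‑triggered enantioselective Tsuji allylation (diallyl carbonate, Bu4N[Ph3SiF2], Pd2(dba)3, (R)‑t‑Bu‑PHOX, THF, 25 °C) to give 3.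

Step 11 may fail because borane attacks the epoxide or the aryl ester, or adds from the methyl‑bearing face. The fallback sets out from 10 and comes back at 24, and puts the oxygen on C6 before the isopropyl group arrives.
- Copper‑catalysed conjugate borylation of the enone (B2pin2, CuCl, Xantphos, NaOtBu, MeOH, THF) adds boron to C6 and a proton to C5, both opposite the angular methyl, giving 6α‑(4,4,5,5‑tetramethyl‑1,3,2‑dioxaborolan‑2‑yl)‑5α‑dauc‑8‑en‑4‑one (isopropyl absent) F3.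
- NaBO3·4H2O oxidises it to the aldol 6α‑hydroxy‑5α‑dauc‑8‑en‑4‑one (isopropyl absent) F4, and Et3SiCl/imidazole gives its triethylsilyl ether F5.
- Addition of 18 with LaCl3·2LiCl gives the chloromagnesium alkoxide F6, and acylation with 17 gives 6α‑(triethylsilyloxy)‑5α‑dauc‑8‑en‑4β‑yl 4‑(tert‑butyldimethylsilyloxy)‑3‑methoxybenzoate F7.
- Bu4NF/AcOH removes both silyl groups to give 6α‑hydroxy‑5α‑dauc‑8‑en‑4β‑yl 4‑hydroxy‑3‑methoxybenzoate F8, and hydroxyl‑directed epoxidation (VO(acac)2, t‑BuOOH, CH2Cl2) delivers the 8α,9α‑epoxide 24.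
- C5 in this fallback rests on kinetic protonation of the enolate, which is less secure than the concerted addition of step 11; no base is used afterwards.

Step 10 may fail because the peracid attacks the methyl‑bearing face or over‑oxidises. The fallback sets out from 20 (isolated by leaving out the fluoride treatment in step 9) and comes back at 22. NBS in acetone–H2O at 0 °C forms the bromonium ion on the face the peracid prefers, and water opens it at the tertiary C8 from the other face, giving the bromohydrin 9β‑bromo‑8α‑hydroxydauc‑5‑en‑4β‑yl 4‑(tert‑butyldimethylsilyloxy)‑3‑methoxybenzoate F2. K2CO3 in MeOH then closes the epoxide with inversion at C9 and cleaves the aryl silyl ether, giving 22 with the oxygen on the face opposite to direct epoxidation.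

**Further compounds**
F1 | step 1 | 1‑methyl‑2‑(trimethylsilyloxy)cyclobut‑1‑ene | CC1=C(O[Si](C)(C)C)CC1
F2 | step 10 | 9β‑bromo‑8α‑hydroxydauc‑5‑en‑4β‑yl 4‑(tert‑butyldimethylsilyloxy)‑3‑methoxybenzoate | COc1cc(C(=O)O[C@@]2(C(C)C)CC[C@]3(C)C[C@@H](Br)[C@@](O)(C)CC=C32)ccc1O[Si](C)(C)C(C)(C)C
F3 | step 11 | (3aR,8S,8aR)‑3a,6‑dimethyl‑8‑(4,4,5,5‑tetramethyl‑1,3,2‑dioxaborolan‑2‑yl)‑3,3a,4,7,8,8a‑hexahydroazulen‑1(2H)‑one (6α‑boryl, 5α‑H in daucane numbering) | O=C1CC[C@]2(C)CC=C(C)C[C@H](B3OC(C)(C)C(C)(C)O3)[C@@H]12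
F4 | step 11 | 8‑hydroxy‑3a,6‑dimethyl‑3,3a,4,7,8,8a‑hexahydroazulen‑1(2H)‑one (6α‑OH, 5α‑H in daucane numbering) | O=C1CC[C@]2(C)CC=C(C)C[C@H](O)[C@@H]12
F5 | step 11 | 3a,6‑dimethyl‑8‑(triethylsilyloxy)‑3,3a,4,7,8,8a‑hexahydroazulen‑1(2H)‑one (6α‑OSiEt3, 5α‑H) | O=C1CC[C@]2(C)CC=C(C)C[C@H](O[Si](CC)(CC)CC)[C@@H]12
F6 | step 11 | chloromagnesium 6α‑(triethylsilyloxy)‑5α‑dauc‑8‑en‑4β‑olate | Cl[Mg]O[C@@]1(C(C)C)CC[C@]2(C)CC=C(C)C[C@H](O[Si](CC)(CC)CC)[C@H]21
F7 | step 11 | 6α‑(triethylsilyloxy)‑5α‑dauc‑8‑en‑4β‑yl 4‑(tert‑butyldimethylsilyloxy)‑3‑methoxybenzoate | COc1cc(C(=O)O[C@@]2(C(C)C)CC[C@]3(C)CC=C(C)C[C@H](O[Si](CC)(CC)CC)[C@H]32)ccc1O[Si](C)(C)C(C)(C)C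
F8 | step 11 | 6α‑hydroxy‑5α‑dauc‑8‑en‑4β‑yl 4‑hydroxy‑3‑methoxybenzoate | COc1cc(C(=O)O[C@@]2(C(C)C)CC[C@]3(C)CC=C(C)C[C@H](O)[C@H]32)ccc1O
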